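**Retrosynthetic overview**
1. The endgame runs on the intact flavone. The O2'-benzyl group is removed last, O3 is methylated before that, and the C3–O bond is first put onto the C3–H flavone.
2. The strategy rests on ring C. The ketone carbon C4 is bonded only to C4a (ring A) and C3. C3=C2 is an enol ether whose C2 holds ring B and O1, which sits on C8a, ortho to C4a. Ring C therefore divides into an ortho-iodophenol (C4a–I, C8a–OH), CO (C4) and an arylacetylene (C3≡C2–ring B).
3. The key disconnection cuts C4a–C4, C4–C3 and O1–C2, all made in one palladium-catalysed carbonylative operation. Ring C is the only ring formed; rings A and B are bought.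
4. The iodide is set ortho to the hydroxyl of 2,3-dimethoxyphenol by carbamate-directed lithiation. The alkyne comes from 2-hydroxy-4,5-dimethoxybenzaldehyde by benzylation and one-carbon homologation.

Key step: step 6

Remark: flavone numbering (O1, C2, C3, C4, C4a, C5–C8, C8a; ring B primed) is used for all chromenones. The target has no stereocentre. The flavone epoxide of step 7 is racemic and loses both its centres in the same flask. Dimethyldioxirane is assumed to be a separately prepared, titrated acetone solution.

**Step 1**
Reactants: 1 2,3-dimethoxyphenol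
Product: 2 2,3-dimethoxyphenyl N,N-diethylcarbamate
Conditions: ClC(O)NEt2, K2CO3, MeCN, reflux
Reagents that add atoms: N,N-diethylcarbamoyl chloride, CCN(CC)C(=O)Cl
Why: O-carbamoylation of the phenol (nucleophilic acyl substitution) installs the strongest oxygen-based directing group for the metalation that follows.

**Step 2**
Reactants: 2 2,3-dimethoxyphenyl N,N-diethylcarbamate
Product: 4 6-iodo-2,3-dimethoxyphenyl N,N-diethylcarbamate, via aryllithium 3 (not isolated)
Conditions: s-BuLi, TMEDA, THF, −78 °C; then I2 in THF, −78 °C → rt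
Reagents that add atoms: iodine, [I][I]; sec-butyllithium, [Li]C(C)CC (its lithium stands only in intermediate 3)
Why: In this directed ortho-metalation the carbamate carbonyl binds s-BuLi·TMEDA and delivers it to C6, its only free ortho position and a stronger call than the methoxy-flanked C4, and the iodine quench at −78 °C forestalls the anionic ortho-Fries shift.

**Step 3**
Reactants: 4 6-iodo-2,3-dimethoxyphenyl N,N-diethylcarbamate
Product: 5 6-iodo-2,3-dimethoxyphenol
Conditions: NaOH (excess), EtOH–H2O, reflux; then aq. HCl
Reagents that add atoms: none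
Why: Basic carbamate hydrolysis (BAc2 acyl substitution) expels the good 2-iodophenoxide leaving group, and the aryl iodide and methyl ethers are inert to hydroxide in refluxing ethanol.

**Step 4**
Reactants: 6 2-hydroxy-4,5-dimethoxybenzaldehyde
Product: 7 2-(benzyloxy)-4,5-dimethoxybenzaldehyde
Conditions: BnBr, K2CO3, DMF, 60 °C
Reagents that add atoms: benzyl bromide, BrCc1ccccc1
Why: Williamson ether synthesis on the only free hydroxyl gives a benzyl ether that tolerates base, hot amine, short dioxirane exposure and MeI, and it leaves at the end under neutral conditions.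

**Step 5**
Reactants: 7 2-(benzyloxy)-4,5-dimethoxybenzaldehyde
Product: 8 1-(benzyloxy)-2-ethynyl-4,5-dimethoxybenzene
Conditions: dimethyl (1-diazo-2-oxopropyl)phosphonate, K2CO3, MeOH, rt
Reagents that add atoms: dimethyl (1-diazo-2-oxopropyl)phosphonate (Ohira–Bestmann reagent), COP(=O)(OC)C(=[N+]=[N-])C(C)=O
Why: The Ohira–Bestmann variant of the Seyferth–Gilbert homologation turns non-enolisable aryl aldehydes into terminal arylacetylenes under mild carbonate conditions that leave all ethers untouched.

**Step 6**
Reactants: 5 6-iodo-2,3-dimethoxyphenol; 8 1-(benzyloxy)-2-ethynyl-4,5-dimethoxybenzene; 9 carbon monoxide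
Product: 12 2-[2-(benzyloxy)-4,5-dimethoxyphenyl]-7,8-dimethoxy-4H-chromen-4-one, via ynone 10 (not isolated), via enaminone 11 (not isolated)
Conditions: PdCl2(PPh3)2 (5 mol%), CO (20 bar), Et2NH (solvent), 8 (1.2 equiv), 120 °C, autoclave, no copper salt
Reagents that add atoms: carbon monoxide 9, [C-]#[O+] (also listed as a reactant); diethylamine, CCNCC (its atoms stand only in intermediate 11 and leave again on ring closure)
Why: Zerovalent palladium, formed from PdCl2(PPh3)2 in the amine, inserts into the C–I bond of 5, CO migrates into the aryl–palladium bond to give ArC(O)PdI(PPh3)2, and the acetylide raised from 8 by diethylamine is joined to the aroyl group by reductive elimination, which makes C4a–C4 and C4–C3 and gives ynone 10. Diethylamine then adds to C2 of 10 to give enaminone 11, and the ortho phenol oxygen O1 replaces the amine at C2 by addition–elimination, a 6-endo closure that forms O1–C2 and completes ring C. The closest known reaction type is the copper-free carbonylative Sonogashira coupling–cyclisation of 2-iodophenols, terminal arylacetylenes and CO to flavones, of which this is a plain application, and no stereocentre is created. Acylation must win over direct alkynylation (the benzofuran channel) and over capture of the acyl complex by the amine; the CO pressure, the absence of copper and the fast-inserting electron-rich aryl–palladium bond serve the first, and the bulk of the secondary amine against a slim sp nucleophile serves the second. The 6-endo closure must win over 5-exo attack at C3 (the aurone channel), and conversion into 11 secures this because C2 is then the only carbon that carries a leaving group. The iodine placed in step 2 fixes C4a next to C8a–OH, so the 7,8-dimethoxy pattern follows without ambiguity.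

**Step 7**
Reactants: 12 2-[2-(benzyloxy)-4,5-dimethoxyphenyl]-7,8-dimethoxy-4H-chromen-4-one
Product: 14 2-[2-(benzyloxy)-4,5-dimethoxyphenyl]-3-hydroxy-7,8-dimethoxy-4H-chromen-4-one, via flavone epoxide 13 (not isolated)
Conditions: dimethyldioxirane (acetone solution, 2 equiv), CH2Cl2, 0 °C → rt; then p-TsOH·H2O (cat.), CH2Cl2, rt
Reagents that add atoms: dimethyldioxirane, CC1(C)OO1
Why: This is the known flavone-to-flavonol conversion, in which dioxirane epoxidises the enol ether C2=C3 bond, acid opens the epoxide at C2 (cation held by O1 and ring B) and H3 is lost, so the two centres of racemic 13 disappear.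

**Step 8**
Reactants: 14 2-[2-(benzyloxy)-4,5-dimethoxyphenyl]-3-hydroxy-7,8-dimethoxy-4H-chromen-4-one
Product: 15 2-[2-(benzyloxy)-4,5-dimethoxyphenyl]-3,7,8-trimethoxy-4H-chromen-4-one
Conditions: MeI, K2CO3, acetone, reflux
Reagents that add atoms: iodomethane, CI
Why: Williamson-type O-methylation of the acidic 3-hydroxyl, the only free hydroxyl in 14, is standard for flavonols.

**Step 9**
Reactants: 15 2-[2-(benzyloxy)-4,5-dimethoxyphenyl]-3,7,8-trimethoxy-4H-chromen-4-one
Product: 16 2-(2-hydroxy-4,5-dimethoxyphenyl)-3,7,8-trimethoxy-4H-chromen-4-one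
Conditions: H2 (1 atm), 10% Pd/C, EtOAc–MeOH, rt
Reagents that add atoms: none
Why: Catalytic hydrogenolysis cleaves the aryl benzyl ether while the tetrasubstituted vinylogous-ester C2=C3 bond stays intact at 1 atm, and the neutral medium avoids opening of ring C and re-closure onto the freed 2'-hydroxyl.

**Compound list**
1 | 2,3-dimethoxyphenol | Oc1cccc(OC)c1OC | starting material
2 | 2,3-dimethoxyphenyl N,N-diethylcarbamate | CCN(CC)C(=O)Oc1cccc(OC)c1OC | intermediate
3 | 6-lithio-2,3-dimethoxyphenyl N,N-diethylcarbamate (not isolated) | [Li]c1ccc(OC)c(OC)c1OC(=O)N(CC)CC | intermediate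
4 | 6-iodo-2,3-dimethoxyphenyl N,N-diethylcarbamate | CCN(CC)C(=O)Oc1c(I)ccc(OC)c1OC | intermediate
5 | 6-iodo-2,3-dimethoxyphenol | Oc1c(I)ccc(OC)c1OC | intermediate
6 | 2-hydroxy-4,5-dimethoxybenzaldehyde | COc1cc(O)c(C=O)cc1OC | starting material
7 | 2-(benzyloxy)-4,5-dimethoxybenzaldehyde | COc1cc(OCc2ccccc2)c(C=O)cc1OC | intermediate
8 | 1-(benzyloxy)-2-ethynyl-4,5-dimethoxybenzene | C#Cc1cc(OC)c(OC)cc1OCc1ccccc1 | intermediate
9 | carbon monoxide | [C-]#[O+] | starting material
10 | 3-[2-(benzyloxy)-4,5-dimethoxyphenyl]-1-(2-hydroxy-3,4-dimethoxyphenyl)prop-2-yn-1-one (not isolated) | COc1ccc(C(=O)C#Cc2cc(OC)c(OC)cc2OCc2ccccc2)c(O)c1OC | intermediate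
11 | (E)-3-[2-(benzyloxy)-4,5-dimethoxyphenyl]-3-(diethylamino)-1-(2-hydroxy-3,4-dimethoxyphenyl)prop-2-en-1-one (not isolated; geometry drawn as E, of no consequence for the closure) | CCN(CC)/C(=C/C(=O)c1ccc(OC)c(OC)c1O)c1cc(OC)c(OC)cc1OCc1ccccc1 | intermediate
12 | 2-[2-(benzyloxy)-4,5-dimethoxyphenyl]-7,8-dimethoxy-4H-chromen-4-one | COc1cc(OCc2ccccc2)c(-c2cc(=O)c3ccc(OC)c(OC)c3o2)cc1OC | intermediate
13 | 2,3-epoxide of 12, oxirane cis-fused to ring C (racemic, one enantiomer drawn; not isolated) | COc1ccc2C(=O)[C@H]3O[C@]3(Oc2c1OC)c1cc(OC)c(OC)cc1OCc1ccccc1 | intermediate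
14 | 2-[2-(benzyloxy)-4,5-dimethoxyphenyl]-3-hydroxy-7,8-dimethoxy-4H-chromen-4-one | COc1cc(OCc2ccccc2)c(-c2oc3c(OC)c(OC)ccc3c(=O)c2O)cc1OC | intermediate
15 | 2-[2-(benzyloxy)-4,5-dimethoxyphenyl]-3,7,8-trimethoxy-4H-chromen-4-one | COc1cc(OCc2ccccc2)c(-c2oc3c(OC)c(OC)ccc3c(=O)c2OC)cc1OC | intermediate
16 | 2-(2-hydroxy-4,5-dimethoxyphenyl)-3,7,8-trimethoxy-4H-chromen-4-one | COc1cc(O)c(-c2oc3c(OC)c(OC)ccc3c(=O)c2OC)cc1OC | target

**Totals**
Total step count: 9.
Longest linear sequence: 7 (steps 1, 2, 3, 6, 7, 8, 9).

**Steps most likely to fail**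

Step 6.
- Risk: CO insertion may be outrun by direct alkynylation. The acyl complex may be intercepted by the amine solvent. With the bulky ortho-benzyloxy ring B, closure may drift towards the 5-exo mode.
- Fallback: ring C is built without palladium or CO, setting out from 7 and returning at 12. Claisen–Schmidt condensation of 7 with bought 1-(2-hydroxy-3,4-dimethoxyphenyl)ethanone F1 (KOH, EtOH, rt) should give the (E)-2'-hydroxychalcone F2. Oxidative cyclisation of F2 (cat. I2, DMSO, 130 °C) then closes ring C by oxa-Michael addition and dehydrogenation to give 12.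

Step 7.
- Risk: epoxidation of the twisted, hindered C2=C3 bond may be slow. Oxidation of the electron-rich ring B or of the benzylic C–H bonds of the protecting group could then compete.
- Fallback: the polarity at C3 is inverted, setting out from 12 and returning at 14. Carbonyl-directed deprotonation with LiN(iPr)2 (THF, −78 °C) should give the 3-lithioflavone F3, and B(OMe)3 traps it as the dimethyl boronate F4. Oxidation of the C–B bond (H2O2, AcOH, 0 °C → rt) then delivers 14.

Step 3.
- Risk: acyl substitution at a carbamate flanked on both sides may be sluggish. Forcing it invites loss of iodine or of a methyl ether.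
- Fallback: the directing group is changed to an acetal that leaves by mild acidolysis, which also removes the anionic Fries risk of step 2. It sets out from 1 and returns at 5. MOMCl and iPr2NEt (CH2Cl2, 0 °C → rt) should give the MOM ether F5. Then n-BuLi (THF, 0 °C) lithiates ortho to the chelating OMOM group to give the aryllithium F6, and I2 converts it into the iodo MOM ether F7. Finally HCl in MeOH (rt) releases 5.

**Further compounds**
F1 | step 6 | 1-(2-hydroxy-3,4-dimethoxyphenyl)ethanone (bought) | CC(=O)c1ccc(OC)c(OC)c1O
F2 | step 6 | (E)-3-[2-(benzyloxy)-4,5-dimethoxyphenyl]-1-(2-hydroxy-3,4-dimethoxyphenyl)prop-2-en-1-one | COc1ccc(C(=O)/C=C/c2cc(OC)c(OC)cc2OCc2ccccc2)c(O)c1OC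
F3 | step 7 | 2-[2-(benzyloxy)-4,5-dimethoxyphenyl]-3-lithio-7,8-dimethoxy-4H-chromen-4-one | [Li]c1c(-c2cc(OC)c(OC)cc2OCc2ccccc2)oc2c(OC)c(OC)ccc2c1=O
F4 | step 7 | dimethyl {2-[2-(benzyloxy)-4,5-dimethoxyphenyl]-7,8-dimethoxy-4-oxo-4H-chromen-3-yl}boronate | COB(OC)c1c(-c2cc(OC)c(OC)cc2OCc2ccccc2)oc2c(OC)c(OC)ccc2c1=O
F5 | step 3 | 1,2-dimethoxy-3-(methoxymethoxy)benzene | COCOc1cccc(OC)c1OC
F6 | step 3 | 1-lithio-3,4-dimethoxy-2-(methoxymethoxy)benzene | [Li]c1ccc(OC)c(OC)c1OCOC
F7 | step 3 | 1-iodo-3,4-dimethoxy-2-(methoxymethoxy)benzene | COCOc1c(I)ccc(OC)c1OC
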